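The pyranone ring (ring C) is cut at O1–C8a and C4–C4a, which turns ring A into a C4a≡C8a aryne and the rest into a β-methoxyacrylic acid that already carries the 4-methoxybenzyl group. In one operation the aryne enters the C–O bond of the carboxylate (oxygen to C8a, acyl carbon to C4a) and the freed phenoxide closes ring C by addition–elimination, giving the chromone directly. The step exploits the ring-fusion bond C4a–C8a of the fully substituted ring A and the C5 methoxy group next to C4a, which polarizes the aryne. Its precursor is an ortho-silylaryl triflate (silicon on C8a, triflate on C4a) with the C7 oxygen masked as a MOM ether; C8 is formylated last.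

Key step: step 9

Remark on the chemistry: ring A carbons are called by their chromone locants (C4a, C5, C6, C7, C8, C8a) from compound 1 onward; compounds 1, 11 and 12 are assumed purchasable; the target has no stereocentre.

Step 1
Reactants: 1 2,4-dihydroxy-3-methylbenzaldehyde
Product: 2 2-hydroxy-4-(methoxymethoxy)-3-methylbenzaldehyde
Conditions: MOMCl, K2CO3, acetone, 0 °C to rt
Reagents that add atoms: chloromethyl methyl ether (MOMCl), COCCl
Why: Williamson-type O-alkylation in which the 2-hydroxyl is held in a hydrogen bond to the aldehyde and flanked on both sides, so the mild base alkylates only the free 4-hydroxyl (the future C7 oxygen).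

Step 2
Reactants: 2 2-hydroxy-4-(methoxymethoxy)-3-methylbenzaldehyde
Product: 3 2-methoxy-4-(methoxymethoxy)-3-methylbenzaldehyde
Conditions: MeI, K2CO3, DMF, rt to 40 °C
Reagents that add atoms: iodomethane, CI
Why: Williamson ether synthesis in which carbonate in DMF opens the chelate and the small electrophile methylates the remaining hindered hydroxyl (the future C5 methoxy) while aldehyde and MOM acetal stay intact.

Step 3
Reactants: 3 2-methoxy-4-(methoxymethoxy)-3-methylbenzaldehyde
Product: 5 2-methoxy-4-(methoxymethoxy)-3-methylphenol, via aryl formate 4 (not isolated)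
Conditions: mCPBA, CH2Cl2, 0 °C to rt; wash with aq NaHCO3/Na2S2O3; then K2CO3 (cat), MeOH, rt
Reagents that add atoms: meta-chloroperoxybenzoic acid (mCPBA), OOC(=O)c1cccc(Cl)c1
Why: Baeyer–Villiger oxidation in its Dakin-type form, in which the aryl group, made electron-rich by its ortho-methoxy and para-MOM-oxy substituents, migrates in preference to hydride to give formate 4, and mild methanolysis then frees the C4a phenol without touching the MOM ether.

Step 4
Reactants: 5 2-methoxy-4-(methoxymethoxy)-3-methylphenol
Product: 6 6-bromo-2-methoxy-4-(methoxymethoxy)-3-methylphenol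
Conditions: NBS (1.0 equiv), iPr2NH (10 mol %), CH2Cl2, −20 to 0 °C
Reagents that add atoms: N-bromosuccinimide, O=C1CCC(=O)N1Br
Why: Amine-mediated ortho-bromination of a phenol (electrophilic aromatic substitution) in which the N-bromoamine is delivered through a hydrogen bond to the hydroxyl, whose only open ortho carbon is C8a, whereas C8 is activated only by the MOM-oxy group and by a methoxy twisted out of conjugation by its two neighbours.

Step 5
Reactants: 6 6-bromo-2-methoxy-4-(methoxymethoxy)-3-methylphenol
Product: 7 [6-bromo-2-methoxy-4-(methoxymethoxy)-3-methylphenoxy]trimethylsilane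
Conditions: HMDS, THF, reflux; evaporate to dryness
Reagents that add atoms: hexamethyldisilazane, C[Si](C)(C)N[Si](C)(C)C
Why: O-Silylation of a phenol by transsilylation with the disilazane, which gives only ammonia beside the product so the moisture-sensitive silyl ether can be carried on after evaporation.

Step 6
Reactants: 7 [6-bromo-2-methoxy-4-(methoxymethoxy)-3-methylphenoxy]trimethylsilane
Product: 10 2-methoxy-4-(methoxymethoxy)-3-methyl-6-(trimethylsilyl)phenyl trifluoromethanesulfonate, via aryllithium 8 (not isolated), via lithium silylphenoxide 9 (not isolated)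
Conditions: n-BuLi, THF, −100 to −78 °C; then Tf2O, −100 to −78 °C
Reagents that add atoms: trifluoromethanesulfonic anhydride, O=S(=O)(OS(=O)(=O)C(F)(F)F)C(F)(F)F
Why: Bromine–lithium exchange is faster than any MOM-directed deprotonation at −100 °C, the ortho-lithio silyl ether 8 undergoes retro-Brook 1,3 O-to-C silyl migration to phenoxide 9 (silicon now on C8a), and O-sulfonylation at low temperature gives the triflate on the C4a oxygen.

Step 7
Reactants: 11 methyl 3-(4-methoxyphenyl)propanoate; 12 methyl formate
Product: 14 methyl (E)-3-methoxy-2-(4-methoxybenzyl)acrylate, via sodium formyl-ester enolate 13 (not isolated)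
Conditions: NaH, HCO2Me (excess), THF, cat MeOH, 0 °C to rt; then DMF, Me2SO4, 0 °C to rt
Reagents that add atoms: methyl formate (compound 12), COC=O; dimethyl sulfate, COS(=O)(=O)OC
Why: Crossed Claisen condensation (C-formylation of the ester enolate, driven by deprotonation of the β-dicarbonyl product) followed by O-alkylation of the ambident enolate 13 by the hard electrophile in DMF, the more stable E enol ether being expected although its geometry does not matter later.

Step 8
Reactants: 14 methyl (E)-3-methoxy-2-(4-methoxybenzyl)acrylate
Product: 15 (E)-3-methoxy-2-(4-methoxybenzyl)acrylic acid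
Conditions: LiOH·H2O, THF/MeOH/H2O, rt to 40 °C; then cold 1 M HCl to pH 3
Reagents that add atoms: lithium hydroxide, [Li+].[OH-]
Why: Ester saponification of a β-methoxyacrylate, a vinylogous carbonate whose enol ether resists hydroxide, with cold and only mildly acidic work-up so that the enol ether is not hydrolysed.

Step 9
Reactants: 10 2-methoxy-4-(methoxymethoxy)-3-methyl-6-(trimethylsilyl)phenyl trifluoromethanesulfonate; 15 (E)-3-methoxy-2-(4-methoxybenzyl)acrylic acid
Product: 20 5-methoxy-3-(4-methoxybenzyl)-7-(methoxymethoxy)-6-methylchromen-4-one, via cesium carboxylate 16 (not isolated), via aryne 17 (not isolated), via cesium acylphenoxide 18 (not isolated), via methoxychromanone enolate 19 (not isolated)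
Conditions: 15 (1.5 equiv), Cs2CO3 (0.75 equiv), MeOH, rt, evaporate, dry by toluene azeotrope; then 10 (1 equiv), CsF (3 equiv), THF, 125 °C, sealed tube
Reagents that add atoms: none
Why: Proposed new method: fluoride removes silicon from C8a and triflate leaves C4a to give aryne 17, carboxylate 16 adds through oxygen at C8a, and the C4a carbanion attacks its own ester carbonyl through a four-membered tetrahedral intermediate (anionic Fries-type 1,3 O-to-C acyl shift) to give acylphenoxide 18. The closest known reaction type is the formal insertion of arynes into the C–O bond of carboxylic acids to give ortho-hydroxyaryl ketones, which with acrylic acids continues by oxa-Michael closure to 4-chromanones; a β-methoxy leaving group on the acrylic acid is the untested element. Ring C (the pyranone) closes by 6-endo-trig oxa-Michael attack of the C8a phenoxide on the β-carbon (bond O1–C2), and enolate 19 expels methoxide by E1cB, which sets the chromone oxidation level without a dehydrogenation. No stereocentre is created in the product: C2 of 19 is transient and the E geometry of 15 is erased, so either alkene isomer converges. The selectivity needed is regiochemical (oxygen to C8a, acyl to C4a) and is secured by the inductively withdrawing C5 methoxy beside C4a, which directs the nucleophile to the distal aryne carbon and stabilises the C4a carbanion, with only hydrogen at C8 on the other flank and a weak, remote counter-effect from the C7 MOM-oxy group. The dry preformed cesium salt keeps proton sources low so that acyl transfer outruns protonation to a simple aryl ester, the donor-substituted β-carbon is a poor acceptor for the carbanion (the coumarin pathway), and the internal Michael acceptor captures the phenoxide before it meets a second aryne.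

Step 10
Reactants: 20 5-methoxy-3-(4-methoxybenzyl)-7-(methoxymethoxy)-6-methylchromen-4-one
Product: 21 7-hydroxy-5-methoxy-3-(4-methoxybenzyl)-6-methylchromen-4-one
Conditions: 3 M HCl, MeOH, 50 °C
Reagents that add atoms: none
Why: Acid-catalysed acetal cleavage (transacetalisation to methanol) removes the MOM group from the C7 oxygen, while the aryl methyl ethers and the chromone are stable to dilute protic acid.

Step 11
Reactants: 21 7-hydroxy-5-methoxy-3-(4-methoxybenzyl)-6-methylchromen-4-one
Product: 22 7-hydroxy-5-methoxy-3-(4-methoxybenzyl)-6-methyl-4-oxochromene-8-carbaldehyde (target CNP0177360.0)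
Conditions: hexamethylenetetramine, AcOH, 100 °C; then 3 M aq HCl, 70 °C
Reagents that add atoms: hexamethylenetetramine, C1N2CN3CN1CN(C2)C3; water, O
Why: Duff reaction in which the iminium ion from hexamethylenetetramine attacks C8, the only unsubstituted carbon of ring A and ortho to the C7 hydroxyl and para to the C5 methoxy, and internal hydride transfer followed by acid hydrolysis releases the aldehyde, the hydroxyl-free anisole ring being inert in acetic acid.

Compound list
1 | 2,4-dihydroxy-3-methylbenzaldehyde | Cc1c(O)ccc(C=O)c1O | starting material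
2 | 2-hydroxy-4-(methoxymethoxy)-3-methylbenzaldehyde | COCOc1ccc(C=O)c(O)c1C | intermediate
3 | 2-methoxy-4-(methoxymethoxy)-3-methylbenzaldehyde | COCOc1ccc(C=O)c(OC)c1C | intermediate
4 | 2-methoxy-4-(methoxymethoxy)-3-methylphenyl formate | COCOc1ccc(OC=O)c(OC)c1C | intermediate (not isolated)
5 | 2-methoxy-4-(methoxymethoxy)-3-methylphenol | COCOc1ccc(O)c(OC)c1C | intermediate
6 | 6-bromo-2-methoxy-4-(methoxymethoxy)-3-methylphenol | COCOc1cc(Br)c(O)c(OC)c1C | intermediate
7 | [6-bromo-2-methoxy-4-(methoxymethoxy)-3-methylphenoxy]trimethylsilane | COCOc1cc(Br)c(O[Si](C)(C)C)c(OC)c1C | intermediate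
8 | [3-methoxy-5-(methoxymethoxy)-4-methyl-2-(trimethylsilyloxy)phenyl]lithium | [Li]c1cc(OCOC)c(C)c(OC)c1O[Si](C)(C)C | intermediate (not isolated)
9 | lithium 2-methoxy-4-(methoxymethoxy)-3-methyl-6-(trimethylsilyl)phenolate | [Li+].[O-]c1c(OC)c(C)c(OCOC)cc1[Si](C)(C)C | intermediate (not isolated)
10 | 2-methoxy-4-(methoxymethoxy)-3-methyl-6-(trimethylsilyl)phenyl trifluoromethanesulfonate | COCOc1cc([Si](C)(C)C)c(OS(=O)(=O)C(F)(F)F)c(OC)c1C | intermediate
11 | methyl 3-(4-methoxyphenyl)propanoate | COC(=O)CCc1ccc(OC)cc1 | starting material
12 | methyl formate | COC=O | starting material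
13 | sodium enolate of methyl 2-formyl-3-(4-methoxyphenyl)propanoate (delocalised anion, geometry not fixed) | [Na+].[O-]C=C(Cc1ccc(OC)cc1)C(=O)OC | intermediate (not isolated)
14 | methyl (E)-3-methoxy-2-(4-methoxybenzyl)acrylate | CO/C=C(\Cc1ccc(OC)cc1)C(=O)OC | intermediate
15 | (E)-3-methoxy-2-(4-methoxybenzyl)acrylic acid | CO/C=C(\Cc1ccc(OC)cc1)C(=O)O | intermediate
16 | cesium (E)-3-methoxy-2-(4-methoxybenzyl)acrylate | CO/C=C(\Cc1ccc(OC)cc1)C(=O)[O-].[Cs+] | intermediate (not isolated)
17 | 3-methoxy-5-(methoxymethoxy)-4-methylbenzyne (1,2-didehydrobenzene; aryne between C4a and C8a) | COCOC1=CC#CC(OC)=C1C | intermediate (not isolated)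
18 | cesium 3-methoxy-2-[(E)-3-methoxy-2-(4-methoxybenzyl)acryloyl]-5-(methoxymethoxy)-4-methylphenolate | CO/C=C(\Cc1ccc(OC)cc1)C(=O)c1c(OC)c(C)c(OCOC)cc1[O-].[Cs+] | intermediate (not isolated)
19 | cesium 2,5-dimethoxy-3-(4-methoxybenzyl)-7-(methoxymethoxy)-6-methyl-2H-chromen-4-olate (racemic at C2, transient) | [Cs+].[O-]C1=C(Cc2ccc(OC)cc2)C(OC)Oc2cc(OCOC)c(C)c(OC)c12 | intermediate (not isolated)
20 | 5-methoxy-3-(4-methoxybenzyl)-7-(methoxymethoxy)-6-methylchromen-4-one | COCOc1cc2occ(Cc3ccc(OC)cc3)c(=O)c2c(OC)c1C | intermediate
21 | 7-hydroxy-5-methoxy-3-(4-methoxybenzyl)-6-methylchromen-4-one | COc1ccc(Cc2coc3cc(O)c(C)c(OC)c3c2=O)cc1 | intermediate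
22 | 7-hydroxy-5-methoxy-3-(4-methoxybenzyl)-6-methyl-4-oxochromene-8-carbaldehyde (CNP0177360.0) | COc1ccc(Cc2coc3c(C=O)c(O)c(C)c(OC)c3c2=O)cc1 | target

Total step count: 11 steps (steps 1–6 to the aryne precursor, steps 7–8 to the acid, steps 9–11 after convergence).
Longest linear sequence: 9 steps (steps 1, 2, 3, 4, 5, 6, 9, 10, 11).

Steps most likely to fail

Step 9 (carries the proposed new method). Three processes could defeat it: protonation of the C4a carbanion before acyl transfer, capture of the aryne by the methoxide released in the flask, or attack of the carbanion on the acrylate β-carbon. The fallback brings in C2 separately by known chemistry, setting out from 10 and 11 and returning at 20. Ester 11 would be saponified (LiOH, THF/H2O) to 3-(4-methoxyphenyl)propanoic acid F1. F1 and triflate 10 with CsF in THF at 125 °C would undergo the established aryne insertion into the C–O bond of a simple carboxylic acid, with the same regiocontrol by the C5 methoxy, to give 1-[6-hydroxy-2-methoxy-4-(methoxymethoxy)-3-methylphenyl]-3-(4-methoxyphenyl)propan-1-one F2. Heating F2 with N,N-dimethylformamide dimethyl acetal in toluene would condense its α-methylene to (E)-3-(dimethylamino)-1-[6-hydroxy-2-methoxy-4-(methoxymethoxy)-3-methylphenyl]-2-(4-methoxybenzyl)prop-2-en-1-one F3, which is not isolated and closes with loss of dimethylamine to chromone 20.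

Step 4. Bromination could drift to C8 (ortho to the MOM-oxy group), or the electron-rich para-alkoxyphenol could be oxidised, in competition with substitution at C8a. The fallback replaces electrophilic halogenation by directed ortho-metalation, setting out from 5 and returning at 10 without passing through 6 and 7. Phenol 5 with isopropyl isocyanate (cat Et3N, CH2Cl2) would give 2-methoxy-4-(methoxymethoxy)-3-methylphenyl N-isopropylcarbamate F4. N-Silylation in the flask (TMSOTf, TMEDA, Et2O), lithiation with n-BuLi at −78 °C at C8a, the only ortho C–H of the strongly directing carbamate, and a TMSCl quench would give after work-up 2-methoxy-4-(methoxymethoxy)-3-methyl-6-(trimethylsilyl)phenyl N-isopropylcarbamate F5. One-pot carbamate cleavage (Et2NH, DBU, MeCN, 40 °C) to 2-methoxy-4-(methoxymethoxy)-3-methyl-6-(trimethylsilyl)phenol F6, not isolated, and triflation with PhNTf2 would deliver 10.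

Step 11. Aminomethylation of the vinylogous-acid phenol could stall, or the benzylic amine intermediate could condense with a second chromone to a diarylmethane before the redox step. The fallback separates C–H functionalisation from C–C bond formation, setting out from 21 and returning at 22. NIS in DMF at 0 °C would iodinate C8 to give 7-hydroxy-8-iodo-5-methoxy-3-(4-methoxybenzyl)-6-methylchromen-4-one F7. Reductive carbonylation of the aryl iodide (PdCl2(PPh3)2 as precatalyst, CO at 1 atm, HCO2Na as hydride source, DMF, 100 °C) would then give aldehyde 22.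

Further compounds
F1 | step 9 | 3-(4-methoxyphenyl)propanoic acid | OC(=O)CCc1ccc(OC)cc1
F2 | step 9 | 1-[6-hydroxy-2-methoxy-4-(methoxymethoxy)-3-methylphenyl]-3-(4-methoxyphenyl)propan-1-one | COCOc1cc(O)c(C(=O)CCc2ccc(OC)cc2)c(OC)c1C
F3 | step 9 | (E)-3-(dimethylamino)-1-[6-hydroxy-2-methoxy-4-(methoxymethoxy)-3-methylphenyl]-2-(4-methoxybenzyl)prop-2-en-1-one | CN(C)/C=C(\Cc1ccc(OC)cc1)C(=O)c1c(O)cc(OCOC)c(C)c1OC
F4 | step 4 | 2-methoxy-4-(methoxymethoxy)-3-methylphenyl N-isopropylcarbamate | COCOc1ccc(OC(=O)NC(C)C)c(OC)c1C
F5 | step 4 | 2-methoxy-4-(methoxymethoxy)-3-methyl-6-(trimethylsilyl)phenyl N-isopropylcarbamate | COCOc1cc([Si](C)(C)C)c(OC(=O)NC(C)C)c(OC)c1C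
F6 | step 4 | 2-methoxy-4-(methoxymethoxy)-3-methyl-6-(trimethylsilyl)phenol | COCOc1cc([Si](C)(C)C)c(O)c(OC)c1C
F7 | step 11 | 7-hydroxy-8-iodo-5-methoxy-3-(4-methoxybenzyl)-6-methylchromen-4-one | COc1ccc(Cc2coc3c(I)c(O)c(C)c(OC)c3c2=O)cc1
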